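The pyranone (C) ring is cut at O1–C8a and at C4–C4a. Ring A then becomes a 3,5-dioxygenated 6-prenylbenzyne (C4a≡C8a) and the O1–C2–C3–C4 chain an enantiopure β-silyloxy ester that already carries C2 (S) and the catechol ring. Fluoride unmasks both partners: the alkoxide adds to C8a, and the C4a carbanion so formed acylates on the ester, which closes ring C in one operation. The step exploits the C5 oxygen next to C4a, which polarises the aryne so that O1 bonds to C8a only. The aryne precursor, a silyl triflate, comes from phloroglucinol by two carbamate-directed metalations in one pot; global acetal cleavage ends the route.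

Key step: step 9

Remark: the (S,S)-TsDPEN–Ru catalyst is assumed to show on β-keto ester 15 the facial sense it shows on acetophenones (aryl as the large group), which gives the (S)-carbinol.

Step 1
Reactants: 1 phloroglucinol
Product: 2 3,5-bis(methoxymethoxy)phenol
Conditions: MOMCl (2.0 equiv), i-Pr2NEt, CH2Cl2/DMF, 0 °C → rt
Reagents that add atoms: chloromethyl methyl ether, COCCl
Why: Base-mediated O-alkylation (MOM protection) of a C3-symmetric triphenol can give only one bis-ether, so only the degree of alkylation has to be controlled, by stoichiometry and chromatographic removal of the mono- and tris-ethers.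

Step 2
Reactants: 2 3,5-bis(methoxymethoxy)phenol
Product: 3 3,5-bis(methoxymethoxy)phenyl N-isopropylcarbamate
Conditions: i-PrNCO, Et3N (cat.), CH2Cl2, rt
Reagents that add atoms: isopropyl isocyanate, CC(C)N=C=O
Why: Amine-catalysed addition of the phenol to the isocyanate (carbamoylation) installs a strong ortho-directing group that can later be removed by mild E1cB cleavage.

Step 3
Reactants: 3 3,5-bis(methoxymethoxy)phenyl N-isopropylcarbamate
Product: 9 3,5-bis(methoxymethoxy)-2-(3-methylbut-2-en-1-yl)-6-(trimethylsilyl)phenyl N-isopropylcarbamate, via N-silyl carbamate 4 (not isolated), via 2-lithio carbamate 5 (not isolated), via N-silyl aryl silane 6 (not isolated), via 6-lithio aryl silane 7 (not isolated), via N-silyl prenyl arene 8 (not isolated)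
Conditions: TBSOTf, TMEDA, Et2O, 0 °C → rt; n-BuLi (2 equiv), TMEDA, −78 °C; TMSCl (1.0 equiv), −78 → 0 °C; n-BuLi, −78 °C; CuBr·SMe2 (10 mol %), prenyl bromide, −78 → −20 °C; aq. NH4Cl
Reagents that add atoms: chlorotrimethylsilane, C[Si](C)(C)Cl; prenyl bromide (1-bromo-3-methylbut-2-ene), CC(C)=CCBr
Why: Two directed ortho-metalations in one pot: the N-silylated carbamate, the strongest director on the ring, should guide n-BuLi first to one of its two equivalent ortho positions (each shared with an OMOM group) for silylation by exactly one equivalent of TMSCl and then, with the N–Si bond still in place, to the only remaining ortho position for copper-catalysed SN2 allylation at the unhindered CH2 terminus of prenyl bromide, and the N–Si bond is hydrolysed on work-up.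

Step 4
Reactants: 9 3,5-bis(methoxymethoxy)-2-(3-methylbut-2-en-1-yl)-6-(trimethylsilyl)phenyl N-isopropylcarbamate
Product: 11 3,5-bis(methoxymethoxy)-2-(3-methylbut-2-en-1-yl)-6-(trimethylsilyl)phenyl trifluoromethanesulfonate, via phenol 10 (not isolated)
Conditions: Et2NH, DBU, MeCN, 40 °C; then PhNTf2, rt
Reagents that add atoms: N-phenylbis(trifluoromethanesulfonimide), O=S(=O)(N(c1ccccc1)S(=O)(=O)C(F)(F)F)C(F)(F)F
Why: E1cB cleavage of the N–H carbamate by DBU (the isocyanate is trapped by Et2NH) frees the phenoxide, which is triflated in the same pot by PhNTf2, the known one-pot route to o-silylaryl triflates (Kobayashi aryne precursors).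

Step 5
Reactants: 12 3',4'-dihydroxyacetophenone
Product: 13 3',4'-bis(methoxymethoxy)acetophenone
Conditions: MOMCl, i-Pr2NEt, CH2Cl2, 0 °C → rt
Reagents that add atoms: chloromethyl methyl ether, COCCl
Why: MOM protection (O-alkylation) of both catechol hydroxyls gives acetals that tolerate the basic, reductive and fluoride steps that follow and leave together with those of ring A at the end.

Step 6
Reactants: 13 3',4'-bis(methoxymethoxy)acetophenone
Product: 15 methyl 3-[3,4-bis(methoxymethoxy)phenyl]-3-oxopropanoate, via sodium enolate 14 (not isolated)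
Conditions: NaH, (MeO)2CO, THF, reflux; AcOH
Reagents that add atoms: dimethyl carbonate, COC(=O)OC
Why: Crossed Claisen condensation (C-methoxycarbonylation) of the ketone enolate with dimethyl carbonate is driven to completion by deprotonation of the β-keto ester to enolate 14.

Step 7
Reactants: 15 methyl 3-[3,4-bis(methoxymethoxy)phenyl]-3-oxopropanoate
Product: 16 methyl (3S)-3-[3,4-bis(methoxymethoxy)phenyl]-3-hydroxypropanoate
Conditions: RuCl[(S,S)-TsDPEN](p-cymene) (1 mol %), HCO2H/Et3N (5:2), DMF, 30 °C
Reagents that add atoms: none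
Why: Noyori asymmetric transfer hydrogenation: in the outer-sphere Ru–H/N–H transfer the aryl group lies next to the η6-arene (CH/π contact), so the (S,S)-catalyst should deliver hydride to the Re face of the aryl ketone and set C3 as S.

Step 8
Reactants: 16 methyl (3S)-3-[3,4-bis(methoxymethoxy)phenyl]-3-hydroxypropanoate
Product: 17 methyl (3S)-3-[3,4-bis(methoxymethoxy)phenyl]-3-[(trimethylsilyl)oxy]propanoate
Conditions: TMSCl, imidazole, CH2Cl2, 0 °C
Reagents that add atoms: chlorotrimethylsilane, C[Si](C)(C)Cl
Why: O-silylation of the secondary alcohol turns it into a fluoride-labile, proton-free alkoxide precursor without touching any bond to C3.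

Step 9
Reactants: 11 3,5-bis(methoxymethoxy)-2-(3-methylbut-2-en-1-yl)-6-(trimethylsilyl)phenyl trifluoromethanesulfonate; 17 methyl (3S)-3-[3,4-bis(methoxymethoxy)phenyl]-3-[(trimethylsilyl)oxy]propanoate
Product: 21 (2S)-5,7-bis(methoxymethoxy)-2-[3,4-bis(methoxymethoxy)phenyl]-8-(3-methylbut-2-en-1-yl)chroman-4-one, via aryne 18 (not isolated), via potassium alkoxide 19 (not isolated), via aryl carbanion 20 (not isolated)
Conditions: KF, 18-crown-6 (1.05 equiv each, portionwise), 17 (1.5 equiv), THF, −20 °C → rt; pH 7 buffer
Reagents that add atoms: none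
Why: Proposed new method: Fluoride sets free the aryne 18 from 11 and the alkoxide 19 from 17, 19 adds to C8a of 18, and the C4a carbanion 20 so formed attacks the ester carbonyl and expels methoxide, which desilylates the next molecule of 17 (as MeOSiMe3) so that the chain goes on with only a catalytic amount of free base. The closest known reactions are the fluoride-mediated annulation of arynes with methyl salicylates to xanthones, the O–H insertion of arynes into aliphatic alcohols and the Parham cycliacylation of 3-(2-lithioaryloxy)propanoic acid derivatives to chroman-4-ones; what is new is an aliphatic β-silyloxy ester as the four-atom partner of the aryne. Ring C is closed by the C4–C4a bond in a 6-exo-trig acyl substitution that follows the intermolecular O1–C8a bond formation, a formal [4+2] annulation. No stereocentre is created: C2 comes from 17 with all four bonds untouched, and its configuration should be kept because alkoxide stays catalytic (limiting fluoride, silyl transfer to methoxide), which should suppress enolisation and retro-oxa-Michael opening of 21. The step needs oxygen to attack C8a and not C4a, which the C5 OMOM group secures by inductive polarisation of the aryne (attack at the remote carbon, carbanion next to oxygen) against the modest steric bias of the C8 prenyl group. It also needs acylation of 20 to outrun protonation, which the proton-free medium (silyl ether instead of alcohol, THF instead of MeCN) and the six-membered transition state secure.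

Step 10
Reactants: 21 (2S)-5,7-bis(methoxymethoxy)-2-[3,4-bis(methoxymethoxy)phenyl]-8-(3-methylbut-2-en-1-yl)chroman-4-one
Product: 22 (2S)-2-(3,4-dihydroxyphenyl)-5,7-dihydroxy-8-(3-methylbut-2-en-1-yl)chroman-4-one (target)
Conditions: 3 M aq. HCl, MeOH, 40 °C
Reagents that add atoms: none
Why: Acid-catalysed acetal methanolysis removes the four MOM groups as dimethoxymethane, and under mild Brønsted acid the flavanone should not open to the chalcone, so C2 is retained, provided the reaction is stopped at full conversion before O7–H adds to the prenyl alkene.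

Compound list
1 | phloroglucinol (benzene-1,3,5-triol) | Oc1cc(O)cc(O)c1 | starting material
2 | 3,5-bis(methoxymethoxy)phenol | COCOc1cc(O)cc(OCOC)c1 | intermediate
3 | 3,5-bis(methoxymethoxy)phenyl N-isopropylcarbamate | COCOc1cc(OCOC)cc(OC(=O)NC(C)C)c1 | intermediate
4 | 3,5-bis(methoxymethoxy)phenyl N-(tert-butyldimethylsilyl)-N-isopropylcarbamate (formed in situ) | COCOc1cc(OCOC)cc(OC(=O)N(C(C)C)[Si](C)(C)C(C)(C)C)c1 | intermediate
5 | 2-lithio derivative of 4, lithium between the carbamate and an OMOM group (formed in situ) | COCOc1cc(OCOC)cc(OC(=O)N(C(C)C)[Si](C)(C)C(C)(C)C)c1[Li] | intermediate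
6 | 3,5-bis(methoxymethoxy)-2-(trimethylsilyl)phenyl N-(tert-butyldimethylsilyl)-N-isopropylcarbamate (formed in situ) | COCOc1cc(OCOC)cc(OC(=O)N(C(C)C)[Si](C)(C)C(C)(C)C)c1[Si](C)(C)C | intermediate
7 | 6-lithio derivative of 6, lithium at the second position ortho to the carbamate (formed in situ) | COCOc1cc(OCOC)c([Li])c(OC(=O)N(C(C)C)[Si](C)(C)C(C)(C)C)c1[Si](C)(C)C | intermediate
8 | 3,5-bis(methoxymethoxy)-2-(3-methylbut-2-en-1-yl)-6-(trimethylsilyl)phenyl N-(tert-butyldimethylsilyl)-N-isopropylcarbamate (formed in situ) | COCOc1cc(OCOC)c(CC=C(C)C)c(OC(=O)N(C(C)C)[Si](C)(C)C(C)(C)C)c1[Si](C)(C)C | intermediate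
9 | 3,5-bis(methoxymethoxy)-2-(3-methylbut-2-en-1-yl)-6-(trimethylsilyl)phenyl N-isopropylcarbamate | COCOc1cc(OCOC)c(CC=C(C)C)c(OC(=O)NC(C)C)c1[Si](C)(C)C | intermediate
10 | 3,5-bis(methoxymethoxy)-2-(3-methylbut-2-en-1-yl)-6-(trimethylsilyl)phenol (in step 4 present as its DBU-H+ phenoxide) | COCOc1cc(OCOC)c(CC=C(C)C)c(O)c1[Si](C)(C)C | intermediate
11 | 3,5-bis(methoxymethoxy)-2-(3-methylbut-2-en-1-yl)-6-(trimethylsilyl)phenyl trifluoromethanesulfonate | COCOc1cc(OCOC)c(CC=C(C)C)c(OS(=O)(=O)C(F)(F)F)c1[Si](C)(C)C | intermediate
12 | 3',4'-dihydroxyacetophenone | CC(=O)c1ccc(O)c(O)c1 | starting material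
13 | 3',4'-bis(methoxymethoxy)acetophenone | CC(=O)c1ccc(OCOC)c(OCOC)c1 | intermediate
14 | sodium enolate of methyl 3-[3,4-bis(methoxymethoxy)phenyl]-3-oxopropanoate (formed in situ) | COC(=O)[CH-]C(=O)c1ccc(OCOC)c(OCOC)c1.[Na+] | intermediate
15 | methyl 3-[3,4-bis(methoxymethoxy)phenyl]-3-oxopropanoate | COC(=O)CC(=O)c1ccc(OCOC)c(OCOC)c1 | intermediate
16 | methyl (3S)-3-[3,4-bis(methoxymethoxy)phenyl]-3-hydroxypropanoate | O[C@H](c1ccc(OCOC)c(OCOC)c1)CC(=O)OC | intermediate
17 | methyl (3S)-3-[3,4-bis(methoxymethoxy)phenyl]-3-[(trimethylsilyl)oxy]propanoate | C[Si](C)(C)O[C@H](c1ccc(OCOC)c(OCOC)c1)CC(=O)OC | intermediate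
18 | 3,5-bis(methoxymethoxy)-6-(3-methylbut-2-en-1-yl)benzyne (formed in situ) | CC(C)=CCC1=C(OCOC)C=C(OCOC)C#C1 | intermediate
19 | potassium (1S)-1-[3,4-bis(methoxymethoxy)phenyl]-3-methoxy-3-oxopropan-1-olate (formed in situ) | [K+].[O-][C@H](c1ccc(OCOC)c(OCOC)c1)CC(=O)OC | intermediate
20 | potassium aryl carbanion: O-arylated 19 with the negative charge on the ring carbon between the ether oxygen and an OMOM group, (S) (formed in situ) | CC(C)=CCc1c(OCOC)cc(OCOC)[c-]c1O[C@H](c1ccc(OCOC)c(OCOC)c1)CC(=O)OC.[K+] | intermediate
21 | (2S)-5,7-bis(methoxymethoxy)-2-[3,4-bis(methoxymethoxy)phenyl]-8-(3-methylbut-2-en-1-yl)chroman-4-one | CC(C)=CCc1c(OCOC)cc(OCOC)c2c1O[C@H](c1ccc(OCOC)c(OCOC)c1)CC2=O | intermediate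
22 | (2S)-2-(3,4-dihydroxyphenyl)-5,7-dihydroxy-8-(3-methylbut-2-en-1-yl)chroman-4-one | CC(C)=CCc1c(O)cc(O)c2c1O[C@H](c1ccc(O)c(O)c1)CC2=O | target

Total step count: 10
Longest linear sequence: 6 steps (steps 1–4, 9 and 10); the ester branch (steps 5–8) joins at step 9.

Steps most likely to fail

1. Step 9 (proposed new method). The carbanion may be protonated or may abstract a C3 proton faster than it acylates. The alkoxide may fragment by retro-aldol cleavage before it meets the aryne. The aryne may be consumed by an ene reaction with the prenyl alkene. Base-induced enolisation and ring opening may erode the configuration at C2. The neighbouring prenyl group may weaken the regiocontrol of the addition. The fallback separates the two bond formations and uses known chemistry. It sets out from 11 and 16. The aryne is generated from 11 (KF, 18-crown-6, THF, −20 °C) in the presence of the free alcohol 16. By the known O–H insertion of arynes into aliphatic alcohols this should give methyl (3S)-3-[3,4-bis(methoxymethoxy)phenyl]-3-[3,5-bis(methoxymethoxy)-2-(3-methylbut-2-en-1-yl)phenoxy]propanoate F1, with oxygen again at the aryne carbon remote from OMOM. Neutral ester hydrolysis (Me3SnOH, 1,2-dichloroethane, 70 °C), chosen to avoid β-elimination of the aryloxide, would give (3S)-3-[3,4-bis(methoxymethoxy)phenyl]-3-[3,5-bis(methoxymethoxy)-2-(3-methylbut-2-en-1-yl)phenoxy]propanoic acid F2. Intramolecular Friedel–Crafts acylation of the only free ortho position through the mixed trifluoroacetic anhydride (TFAA, 2,6-di-tert-butylpyridine, CH2Cl2, 0 °C) would close ring C without touching C2. The fallback comes back to the route at 21.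

2. Step 3. The first deprotonation may take place between the two OMOM groups. Silylation with a single equivalent of TMSCl may be incomplete, so that the second metalation starts from a mixture. Deprotonation of the crowded, silylated ring may be slow. The ortho-lithiated carbamate may undergo an anionic ortho-Fries shift on warming. The allylation may proceed with allylic transposition (SN2′). The fallback replaces both deprotonations by a bromine–lithium exchange with silyl migration and the allylation by a sigmatropic shift. It sets out from 2. ortho-Selective bromination (NBS, cat. i-Pr2NH, CH2Cl2, −78 → 0 °C) gives 2-bromo-3,5-bis(methoxymethoxy)phenol F3. Palladium-catalysed O-allylation with tert-butyl 2-methylbut-3-en-2-yl carbonate (Pd(PPh3)4, THF, 0 °C) gives 2-bromo-3,5-bis(methoxymethoxy)-1-[(2-methylbut-3-en-2-yl)oxy]benzene F4. Aromatic Claisen rearrangement (xylene, 130 °C) transfers the allyl unit with transposition to the only free ortho position and gives 2-bromo-3,5-bis(methoxymethoxy)-6-(3-methylbut-2-en-1-yl)phenol F5. O-Silylation (HMDS, THF, 60 °C) gives [2-bromo-3,5-bis(methoxymethoxy)-6-(3-methylbut-2-en-1-yl)phenoxy]trimethylsilane F6. Bromine–lithium exchange (n-BuLi, THF, −78 °C → rt) is followed by 1,3-migration of silicon from oxygen to carbon (retro-Brook rearrangement), and aqueous work-up frees the phenol. The fallback comes back to the route at 10, which is isolated and triflated (PhNTf2, DBU, MeCN) to 11.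

3. Step 10. Under Brønsted acid the C7 hydroxyl may add to the prenyl alkene (chroman formation), the alkene may be hydrated, or the flavanone may open and close again with loss of configuration at C2. The fallback avoids protic acid by exchanging the acetals for silyl ethers. It sets out from 21. TMSOTf and 2,2′-bipyridyl (CH2Cl2, 0 °C → rt) should convert the four aryl MOM ethers into aryl silyl ethers and give in situ (2S)-5,7-bis[(trimethylsilyl)oxy]-2-{3,4-bis[(trimethylsilyl)oxy]phenyl}-8-(3-methylbut-2-en-1-yl)chroman-4-one F7. Addition of water then hydrolyses the labile aryl silyl ethers at near-neutral pH. The fallback comes back to the route at 22.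

Further compounds
F1 | step 9 | methyl (3S)-3-[3,4-bis(methoxymethoxy)phenyl]-3-[3,5-bis(methoxymethoxy)-2-(3-methylbut-2-en-1-yl)phenoxy]propanoate | CC(C)=CCc1c(OCOC)cc(OCOC)cc1O[C@H](c1ccc(OCOC)c(OCOC)c1)CC(=O)OC
F2 | step 9 | (3S)-3-[3,4-bis(methoxymethoxy)phenyl]-3-[3,5-bis(methoxymethoxy)-2-(3-methylbut-2-en-1-yl)phenoxy]propanoic acid | CC(C)=CCc1c(OCOC)cc(OCOC)cc1O[C@H](c1ccc(OCOC)c(OCOC)c1)CC(=O)O
F3 | step 3 | 2-bromo-3,5-bis(methoxymethoxy)phenol | COCOc1cc(OCOC)c(Br)c(O)c1
F4 | step 3 | 2-bromo-3,5-bis(methoxymethoxy)-1-[(2-methylbut-3-en-2-yl)oxy]benzene | COCOc1cc(OCOC)c(Br)c(OC(C)(C)C=C)c1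
F5 | step 3 | 2-bromo-3,5-bis(methoxymethoxy)-6-(3-methylbut-2-en-1-yl)phenol | COCOc1cc(OCOC)c(CC=C(C)C)c(O)c1Br
F6 | step 3 | [2-bromo-3,5-bis(methoxymethoxy)-6-(3-methylbut-2-en-1-yl)phenoxy]trimethylsilane | COCOc1cc(OCOC)c(CC=C(C)C)c(O[Si](C)(C)C)c1Br
F7 | step 10 | (2S)-5,7-bis[(trimethylsilyl)oxy]-2-{3,4-bis[(trimethylsilyl)oxy]phenyl}-8-(3-methylbut-2-en-1-yl)chroman-4-one | CC(C)=CCc1c(O[Si](C)(C)C)cc(O[Si](C)(C)C)c2c1O[C@H](c1ccc(O[Si](C)(C)C)c(O[Si](C)(C)C)c1)CC2=O
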